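The route rests on a biomimetic disconnection of the trans-decalin (labdane numbering). Rings A and B are closed in one cyclase-mediated, proton-initiated cation–olefin cascade of an open-chain E,E-farnesyl benzyloxymethyl ketone: the C4–C5 and C9–C10 bonds form and the C8 cation is captured by the C13 carbonyl oxygen. The step exploits the trans fusion of rings A and B (C5-H, C10-CH3) and the trans-diequatorial C8–O/C9–C11 pair on ring B with its fully substituted C8, the imprint of a chair–chair folded polyene. Hydrolysis of the temporary pyran frees the C8 hydroxyl and the C13 ketone; methylenation, O-allylation, ring-closing metathesis (C13=C14) and asymmetric hydrogenation then build the eight-membered oxocane ring and set C13.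

Key step: step 2

Numbering: labdane numbering is used for all cyclized compounds. Ring A is C1–C5 with C10, ring B is C5–C10; C18 and C19 are the methyls on C4, C20 the methyl on C10, C17 the methyl on C8. The oxocane ring is C8–O–C15–C14–C13–C12–C11–C9, and C16 is the acetoxymethyl carbon on C13. The target is (5S,8R,9R,10S,13R)-8α,15-epoxylabdan-16-yl acetate.

Assumption: which antipode of the P,N ligand in step 6 leads to 13R cannot be derived on paper with certainty; a test reaction with both antipodes should fix it, and the route is written with the antipode that gives 13R.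

Step 1
Reactants: 1 (2E,6E)-farnesyl bromide; 2 ethyl 4-(benzyloxy)-3-oxobutanoate
Product: 4 (5E,9E)-1-(benzyloxy)-6,10,14-trimethylpentadeca-5,9,13-trien-2-one, via alkylated β-keto ester 3 (not isolated)
Conditions: NaH, THF, 0 °C to rt; then 2 M NaOH, MeOH, 50 °C; then 2 M HCl to pH 3, 50 °C
Reagents that add atoms: none
Why: Acetoacetic ester synthesis, in which SN2 C-alkylation of the sodium enolate of 2 by the primary allylic bromide keeps both E alkenes and saponification–decarboxylation of 3 leaves the ketone; no stereocenter is formed.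

Step 2
Reactants: 4 (5E,9E)-1-(benzyloxy)-6,10,14-trimethylpentadeca-5,9,13-trien-2-one
Product: 6 16-(benzyloxy)-8α-hydroxy-14,15-dinorlabdan-13-one, via cyclic enol ether 5 (not isolated)
Conditions: squalene–hopene cyclase of Alicyclobacillus acidocaldorius (E. coli cell lysate), citrate buffer pH 6.0, Triton X-100, 55 °C; then extraction and 1 M HCl, THF/H2O, rt
Reagents that add atoms: water, O
Why: The cyclase binds 4 in a chair–chair fold and its active-site aspartic acid protonates C3 of the terminal alkene; C5 of the C5=C10 alkene then attacks C4 (ring A), C9 of the C8=C9 alkene attacks C10 (ring B, the C9–C10 bond), the C8 cation is captured on its α face by the C13 carbonyl oxygen and loss of a proton from C12 gives 5, which the acidic work-up hydrolyses to 6. The closest known reactions are the squalene–hopene cyclase conversions of homofarnesol to ambrox and of farnesylacetone to sclareol oxide, themselves copies of the proton-initiated cyclization of geranylgeranyl diphosphate to the labdane bicycle. Rings A and B both close in the 6-endo-trig mode, and the temporary pyran ring closes by six-membered attack of the carbonyl oxygen on the cation. C5, C10, C9 and C8 arise by anti addition across the two E alkenes in the chair–chair fold (trans ring fusion, 9β side chain, 8α oxygen with 8β methyl), and the absolute sense (5S,8R,9R,10S) is imposed by the enzyme pocket, as in hopene and ambrox. The step needs oxygen capture at C8 to win over proton loss and needs full bicyclization; the six-membered reach of the ketone oxygen, the E,E geometry bought with 1 and the enclosed active site should secure both.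

Step 3
Reactants: 6 16-(benzyloxy)-8α-hydroxy-14,15-dinorlabdan-13-one; 7 methyltriphenylphosphonium bromide
Product: 8 (1R,2R,4aS,8aS)-1-{3-[(benzyloxy)methyl]but-3-en-1-yl}-2,5,5,8a-tetramethyldecahydronaphthalen-2-ol
Conditions: Ph3PCH3Br (3.5 equiv), KOtBu (3.5 equiv), THF, 0 °C to reflux
Reagents that add atoms: methyltriphenylphosphonium bromide (7), C[P+](c1ccccc1)(c1ccccc1)c1ccccc1.[Br-]
Why: Wittig methylenation with excess ylide, which tolerates the tertiary alkoxide and opens the ring-chain tautomer of 6; no stereocenter is formed.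

Step 4
Reactants: 8 (1R,2R,4aS,8aS)-1-{3-[(benzyloxy)methyl]but-3-en-1-yl}-2,5,5,8a-tetramethyldecahydronaphthalen-2-ol; 9 allyl bromide
Product: 10 (1R,2R,4aS,8aS)-1-{3-[(benzyloxy)methyl]but-3-en-1-yl}-2,5,5,8a-tetramethyl-2-(prop-2-en-1-yloxy)decahydronaphthalene
Conditions: KH, allyl bromide, Bu4NI (cat.), THF, 0 to 40 °C
Reagents that add atoms: allyl bromide (9), C=CCBr
Why: Williamson etherification of the potassium alkoxide of the equatorial tertiary C8 alcohol with a reactive allylic bromide; the C8–O bond is not broken, so C8 keeps its configuration.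

Step 5
Reactants: 10 (1R,2R,4aS,8aS)-1-{3-[(benzyloxy)methyl]but-3-en-1-yl}-2,5,5,8a-tetramethyl-2-(prop-2-en-1-yloxy)decahydronaphthalene
Product: 11 (5S,8R,9R,10S)-16-(benzyloxy)-8α,15-epoxylabd-13-ene (trans-fused oxocene with the C13=C14 double bond)
Conditions: second-generation Grubbs catalyst RuCl2(=CHPh)(PCy3)(H2IMes) (10 mol %), 1,4-benzoquinone (cat.), toluene (2 mM), 80 °C
Reagents that add atoms: none
Why: Ring-closing metathesis, in which the ruthenium carbene loads on the monosubstituted allyl ether and closes onto the 1,1-disubstituted alkene with loss of ethylene; the trans-diequatorial O8/C11 pair on ring B holds the two chains gauche, which should favour the eight-membered ring, and the new alkene is cis within the ring.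

Step 6
Reactants: 11 (5S,8R,9R,10S)-16-(benzyloxy)-8α,15-epoxylabd-13-ene
Product: 12 (5S,8R,9R,10S,13R)-16-(benzyloxy)-8α,15-epoxylabdane
Conditions: [Ir(cod)(tBu-PHOX)][B(C6H3-3,5-(CF3)2)4] (2 mol %, ligand antipode matched for 13R), H2 (50 bar), CH2Cl2, rt
Reagents that add atoms: none
Why: Iridium-catalysed asymmetric hydrogenation of an unfunctionalised trisubstituted alkene (Pfaltz type), in which the chiral P,N ligand selects the face of the geometrically fixed ring alkene and so should set C13 as R under catalyst control, while the benzyl ether and the tertiary ether are inert.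

Step 7
Reactants: 12 (5S,8R,9R,10S,13R)-16-(benzyloxy)-8α,15-epoxylabdane
Product: 13 (5S,8R,9R,10S,13R)-8α,15-epoxylabdan-16-ol
Conditions: H2 (1 atm), 10% Pd/C, EtOAc/EtOH, rt
Reagents that add atoms: none
Why: Hydrogenolysis of the benzyl ether over Pd/C; the dialkyl ether of the oxocane and all stereocenters should be unaffected.

Step 8
Reactants: 13 (5S,8R,9R,10S,13R)-8α,15-epoxylabdan-16-ol; 14 acetic anhydride
Product: 15 (5S,8R,9R,10S,13R)-8α,15-epoxylabdan-16-yl acetate
Conditions: Ac2O, pyridine, DMAP (cat.), CH2Cl2, rt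
Reagents that add atoms: acetic anhydride (14), CC(=O)OC(C)=O
Why: DMAP-catalysed acetylation of the primary alcohol; no stereocenter is touched.

Compound list
1 | (2E,6E)-farnesyl bromide, (2E,6E)-1-bromo-3,7,11-trimethyldodeca-2,6,10-triene | CC(C)=CCC/C(C)=C/CC/C(C)=C/CBr | starting material
2 | ethyl 4-(benzyloxy)-3-oxobutanoate | CCOC(=O)CC(=O)COCc1ccccc1 | starting material
3 | ethyl (4E,8E)-2-[(benzyloxy)acetyl]-5,9,13-trimethyltetradeca-4,8,12-trienoate (alkylated β-keto ester) | CCOC(=O)C(C/C=C(C)/CC/C=C(C)/CCC=C(C)C)C(=O)COCc1ccccc1 | intermediate (not isolated)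
4 | (5E,9E)-1-(benzyloxy)-6,10,14-trimethylpentadeca-5,9,13-trien-2-one | CC(C)=CCC/C(C)=C/CC/C(C)=C/CCC(=O)COCc1ccccc1 | intermediate
5 | 16-(benzyloxy)-8α,13-epoxy-14,15-dinorlabd-12-ene, (4aR,6aS,10aS,10bR)-3-[(benzyloxy)methyl]-4a,7,7,10a-tetramethyl-4a,5,6,6a,7,8,9,10,10a,10b-decahydro-1H-benzo[f]chromene (cyclic enol ether) | C1=C(COCc2ccccc2)O[C@]3(C)CC[C@H]4C(C)(C)CCC[C@]4(C)[C@H]3C1 | intermediate (not isolated)
6 | 16-(benzyloxy)-8α-hydroxy-14,15-dinorlabdan-13-one, 1-(benzyloxy)-4-[(1R,2R,4aS,8aS)-2-hydroxy-2,5,5,8a-tetramethyldecahydronaphthalen-1-yl]butan-2-one | O[C@]1(C)CC[C@H]2C(C)(C)CCC[C@]2(C)[C@H]1CCC(=O)COCc1ccccc1 | intermediate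
7 | methyltriphenylphosphonium bromide | C[P+](c1ccccc1)(c1ccccc1)c1ccccc1.[Br-] | starting material
8 | (1R,2R,4aS,8aS)-1-{3-[(benzyloxy)methyl]but-3-en-1-yl}-2,5,5,8a-tetramethyldecahydronaphthalen-2-ol | O[C@]1(C)CC[C@H]2C(C)(C)CCC[C@]2(C)[C@H]1CCC(=C)COCc1ccccc1 | intermediate
9 | allyl bromide | C=CCBr | starting material
10 | (1R,2R,4aS,8aS)-1-{3-[(benzyloxy)methyl]but-3-en-1-yl}-2,5,5,8a-tetramethyl-2-(prop-2-en-1-yloxy)decahydronaphthalene | C=CCO[C@]1(C)CC[C@H]2C(C)(C)CCC[C@]2(C)[C@H]1CCC(=C)COCc1ccccc1 | intermediate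
11 | (5S,8R,9R,10S)-16-(benzyloxy)-8α,15-epoxylabd-13-ene | c1ccccc1COC/C1=C/CO[C@]2(C)CC[C@H]3C(C)(C)CCC[C@]3(C)[C@H]2CC1 | intermediate
12 | (5S,8R,9R,10S,13R)-16-(benzyloxy)-8α,15-epoxylabdane | c1ccccc1COC[C@H]1CCO[C@]2(C)CC[C@H]3C(C)(C)CCC[C@]3(C)[C@H]2CC1 | intermediate
13 | (5S,8R,9R,10S,13R)-8α,15-epoxylabdan-16-ol | OC[C@H]1CCO[C@]2(C)CC[C@H]3C(C)(C)CCC[C@]3(C)[C@H]2CC1 | intermediate
14 | acetic anhydride | CC(=O)OC(C)=O | starting material
15 | (5S,8R,9R,10S,13R)-8α,15-epoxylabdan-16-yl acetate | CC(=O)OC[C@H]1CCO[C@]2(C)CC[C@H]3C(C)(C)CCC[C@]3(C)[C@H]2CC1 | target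

Total step count: 8
Longest linear sequence: 8 steps (1 to 15)

Steps most likely to fail

Step 2. The benzyloxymethyl ketone tail may bind unproductively in the cyclase, or the C8 cation may be quenched by proton loss before the ketone oxygen reaches it, so that olefinic mono- or bicycles form in place of the enol ether. The fallback sets out from 1 and moves the oxygen terminator to a smaller, better precedented carboxyl group. The dianion of acetic acid (LiN(iPr)2, THF/HMPA, 0 °C) is alkylated by 1 to (4E,8E)-5,9,13-trimethyltetradeca-4,8,12-trienoic acid F1. F1 is cyclized by the same cyclase, or by a confined chiral Brønsted acid in a fluorinated alcohol, to the δ-lactone ambreinolide F2. Addition of (benzyloxymethyl)lithium (Bu3SnCH2OBn, nBuLi, THF, −78 °C) to F2 should stop at the hemiketal stage and comes back to the route at 6.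

Step 6. Facial selectivity may be poor if the conformation of the oxocene overrides the ligand, or the double bond may migrate before it is reduced. The fallback sets out from 11 and replaces kinetic catalyst control by separation and recycling through an epimerizable center. H2 over Pd/C reduces the alkene and cleaves the benzyl ether in one operation to give 13 together with its C13 epimer, (5S,8R,9R,10S,13S)-8α,15-epoxylabdan-16-ol F7. After chromatographic separation, F7 is oxidized with Dess–Martin periodinane to 8α,15-epoxylabdan-16-al F8, which is equilibrated at C13 with DBU, reduced with NaBH4 and separated again. The material thus converges on 13, where the route is rejoined.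

Step 4. Alkylation of the hindered tertiary alkoxide may be slow, with allyl bromide consumed by side reactions and 8 recovered. The fallback sets out from 8 and builds the C8–O–C15 link by acylation and later reduction. The potassium alkoxide of 8 and acryloyl chloride (THF, −78 to 0 °C) give the acrylate of 8, F3. Ring-closing metathesis with the second-generation Hoveyda–Grubbs catalyst RuCl2(H2IMes)(=CH-C6H4-2-OiPr) in toluene at 80 °C gives the unsaturated eight-membered lactone 16-(benzyloxy)-labd-13-en-15,8α-olide F4. CuH-catalysed asymmetric conjugate reduction (Cu(OAc)2, DTBM-SEGPHOS, polymethylhydrosiloxane, tBuOH, toluene) should set C13 in (13R)-16-(benzyloxy)-labdan-15,8α-olide F5. Reductive acetylation (iBu2AlH, CH2Cl2, −78 °C; then Ac2O, pyridine, DMAP) gives the α-acetoxy ether (13R)-15-acetoxy-16-(benzyloxy)-8α,15-epoxylabdane F6. Et3SiH with BF3·OEt2 at −78 °C reduces F6 to 12, where the route is rejoined.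

Further compounds
F1 | step 2 | (4E,8E)-5,9,13-trimethyltetradeca-4,8,12-trienoic acid (farnesylacetic acid) | CC(C)=CCC/C(C)=C/CC/C(C)=C/CCC(=O)O
F2 | step 2 | ambreinolide, (4aR,6aS,10aS,10bR)-4a,7,7,10a-tetramethyldodecahydro-3H-benzo[f]chromen-3-one | O=C1O[C@]2(C)CC[C@H]3C(C)(C)CCC[C@]3(C)[C@H]2CC1
F3 | step 4 | (1R,2R,4aS,8aS)-1-{3-[(benzyloxy)methyl]but-3-en-1-yl}-2,5,5,8a-tetramethyldecahydronaphthalen-2-yl prop-2-enoate | C=CC(=O)O[C@]1(C)CC[C@H]2C(C)(C)CCC[C@]2(C)[C@H]1CCC(=C)COCc1ccccc1
F4 | step 4 | (5S,8R,9R,10S)-16-(benzyloxy)-labd-13-en-15,8α-olide | c1ccccc1COC/C1=C/C(=O)O[C@]2(C)CC[C@H]3C(C)(C)CCC[C@]3(C)[C@H]2CC1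
F5 | step 4 | (5S,8R,9R,10S,13R)-16-(benzyloxy)-labdan-15,8α-olide | c1ccccc1COC[C@H]1CC(=O)O[C@]2(C)CC[C@H]3C(C)(C)CCC[C@]3(C)[C@H]2CC1
F6 | step 4 | (5S,8R,9R,10S,13R)-15-acetoxy-16-(benzyloxy)-8α,15-epoxylabdane (C15 epimers) | c1ccccc1COC[C@H]1CC(OC(C)=O)O[C@]2(C)CC[C@H]3C(C)(C)CCC[C@]3(C)[C@H]2CC1
F7 | step 6 | (5S,8R,9R,10S,13S)-8α,15-epoxylabdan-16-ol | OC[C@@H]1CCO[C@]2(C)CC[C@H]3C(C)(C)CCC[C@]3(C)[C@H]2CC1
F8 | step 6 | (5S,8R,9R,10S)-8α,15-epoxylabdan-16-al (C13 epimers) | O=CC1CCO[C@]2(C)CC[C@H]3C(C)(C)CCC[C@]3(C)[C@H]2CC1
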